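## Retrosynthetic overview

1. **22 ⇐ 21:** Schenck ene reaction of singlet oxygen on the Δ4(5) alkene installs the 5α‑OOH and the Δ4(15) alkene; no ring is formed.
2. **21 ⇐ 20:** the second ring (decalin) comes from proton‑triggered transannular C5–C10 closure of a germacra‑1(10),4‑diene.
3. **20 ⇐ 17:** the first ring (cyclodecadiene) is closed by SE2′ attack of the C7=C11–C13 allyl unit on a C8 aldehyde (C7–C8 bond), regenerating the C11=C13 methylene; the alkoxide is trapped as the acetate in the flask.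
4. **17 ⇐** but‑3‑yn‑1‑ol (C8, C9, C10, C1) + Me3Al (C14) + oxirane (C2, C3) + pent‑3‑yn‑1‑ol (C15, C4–C7) + methyl propiolate (C11–C13); C3 is set by a catalytic asymmetric alkenylzinc addition.

Assumption: the SMILES is read as the eudesmane with 3β‑isobutyrate, 5α‑OOH, 7β side chain, 8β‑acetate and 10β‑methyl (3S,5S,7R,8R,10R); eudesmane/germacrane numbering C1–C15 is used for every intermediate.

## Route

**Step 1**
Reactants: 1 but‑3‑yn‑1‑ol
Product: 2 tert‑butyl(but‑3‑yn‑1‑yloxy)dimethylsilane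
Conditions: TBSCl, imidazole, CH2Cl2, 0 °C → rt
Reagents that add atoms: tert‑butyldimethylsilyl chloride, CC(C)(C)[Si](C)(C)Cl
Why: standard silylation of a primary alcohol, masking C8–OH through the organometallic steps.

**Step 2**
Reactants: 2 tert‑butyl(but‑3‑yn‑1‑yloxy)dimethylsilane
Product: 5 (E)‑6‑[(tert‑butyldimethylsilyl)oxy]‑4‑methylhex‑3‑en‑1‑ol, via alkenyldimethylalane 3 (not isolated), via lithium alkenylalanate 4 (not isolated)
Conditions: Me3Al, Cp2ZrCl2 (0.25 equiv), CH2Cl2, 0 °C → rt; n‑BuLi, THF, −78 °C; ethylene oxide, −78 °C → rt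
Reagents that add atoms: trimethylaluminium, C[Al](C)C; ethylene oxide, C1CO1
Why: Negishi Zr‑catalysed carboalumination adds Me–Al syn across the alkyne (sets the E‑C1=C10 alkene and C14), and the derived alanate opens oxirane with retention of alkene geometry to append C2–C3.

**Step 3**
Reactants: 5 (E)‑6‑[(tert‑butyldimethylsilyl)oxy]‑4‑methylhex‑3‑en‑1‑ol
Product: 6 (E)‑6‑[(tert‑butyldimethylsilyl)oxy]‑4‑methylhex‑3‑enal
Conditions: DMP, NaHCO3, CH2Cl2, 0 °C; used crude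
Reagents that add atoms: none
Why: Dess–Martin oxidation is non‑basic, so the β,γ‑unsaturated aldehyde is not isomerised into conjugation.

**Step 4**
Reactants: 7 pent‑3‑yn‑1‑ol
Product: 8 triethyl(pent‑3‑yn‑1‑yloxy)silane
Conditions: TESCl, imidazole, CH2Cl2, 0 °C
Reagents that add atoms: chlorotriethylsilane, CC[Si](Cl)(CC)CC
Why: standard silylation; TES is chosen because step 6 converts it directly into the aldehyde while TBS survives.

**Step 5**
Reactants: 8 triethyl(pent‑3‑yn‑1‑yloxy)silane; 6 (E)‑6‑[(tert‑butyldimethylsilyl)oxy]‑4‑methylhex‑3‑enal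
Product: 12 (3E,5S,7E)‑10‑[(tert‑butyldimethylsilyl)oxy]‑4,8‑dimethyl‑1‑[(triethylsilyl)oxy]deca‑3,7‑dien‑5‑yl 2‑methylpropanoate, via alkenylzirconocene chloride 9 (not isolated), via alkenyl(methyl)zinc 10 (not isolated), via methylzinc alkoxide 11 (not isolated)
Conditions: Cp2Zr(H)Cl, CH2Cl2, rt; Me2Zn, toluene, −65 °C; chiral amino‑thiol ligand (10 mol %, enantiomer giving Re‑face addition), 6, −30 °C; then (i‑PrCO)2O, DMAP (cat.), 0 °C → rt
Reagents that add atoms: isobutyric anhydride, CC(C)C(=O)OC(=O)C(C)C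
Why: syn‑hydrozirconation places Zr on the methyl‑bearing alkyne carbon (E‑C4=C5), Zr→Zn transmetalation and ligand‑controlled Re‑face addition of the alkenylzinc to the aldehyde (catalytic asymmetric alkenylzinc addition) set C3 as S, and the zinc alkoxide is acylated in the flask.

**Step 6**
Reactants: 12 (3E,5S,7E)‑10‑[(tert‑butyldimethylsilyl)oxy]‑4,8‑dimethyl‑1‑[(triethylsilyl)oxy]deca‑3,7‑dien‑5‑yl 2‑methylpropanoate
Product: 13 (3E,5S,7E)‑10‑[(tert‑butyldimethylsilyl)oxy]‑4,8‑dimethyl‑1‑oxodeca‑3,7‑dien‑5‑yl 2‑methylpropanoate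
Conditions: IBX, DMSO, rt; used at once
Reagents that add atoms: none
Why: IBX in DMSO cleaves a primary TES ether and oxidises the freed alcohol in one pot while the TBS ether survives, and the base‑free medium avoids enolisation of the β,γ‑unsaturated aldehyde (which could expel the C3 ester).

**Step 7**
Reactants: 13 (3E,5S,7E)‑10‑[(tert‑butyldimethylsilyl)oxy]‑4,8‑dimethyl‑1‑oxodeca‑3,7‑dien‑5‑yl 2‑methylpropanoate
Product: 15 methyl (5E,7S,9E)‑3‑acetoxy‑12‑[(tert‑butyldimethylsilyl)oxy]‑6,10‑dimethyl‑2‑methylidene‑7‑(2‑methylpropanoyloxy)dodeca‑5,9‑dienoate (both C3 epimers), via diisobutylaluminium alkoxide 14 (not isolated)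
Conditions: DIBAL‑H, HMPA, THF, 0 °C; methyl propiolate; 13, 0 °C → rt; then Ac2O, pyridine, 0 °C
Reagents that add atoms: methyl propiolate, C#CC(=O)OC; acetic anhydride, CC(=O)OC(C)=O
Why: 1,4‑hydroalumination of methyl propiolate gives the α‑aluminoacrylate, which adds to the aldehyde (vinylalumination, a Baylis–Hillman equivalent suited to enolisable aldehydes), and the aluminium alkoxide is acetylated in situ; the new carbinol centre (C7) is a mixture that is erased in step 10.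

**Step 8**
Reactants: 15 methyl (5E,7S,9E)‑3‑acetoxy‑12‑[(tert‑butyldimethylsilyl)oxy]‑6,10‑dimethyl‑2‑methylidene‑7‑(2‑methylpropanoyloxy)dodeca‑5,9‑dienoate
Product: 16 methyl (5E,7S,9E)‑3‑acetoxy‑12‑hydroxy‑6,10‑dimethyl‑2‑methylidene‑7‑(2‑methylpropanoyloxy)dodeca‑5,9‑dienoate
Conditions: HF (48 % aq.), MeCN, 0 °C
Reagents that add atoms: none
Why: fluoride cleavage of the primary TBS ether under mildly acidic conditions that leave the three esters and the acrylate untouched.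

**Step 9**
Reactants: 16 methyl (5E,7S,9E)‑3‑acetoxy‑12‑hydroxy‑6,10‑dimethyl‑2‑methylidene‑7‑(2‑methylpropanoyloxy)dodeca‑5,9‑dienoate
Product: 17 methyl (5E,7S,9E)‑3‑acetoxy‑6,10‑dimethyl‑2‑methylidene‑7‑(2‑methylpropanoyloxy)‑12‑oxododeca‑5,9‑dienoate
Conditions: DMP, NaHCO3, CH2Cl2, 0 °C; used at once
Reagents that add atoms: none
Why: non‑basic Dess–Martin oxidation gives the C8 aldehyde without moving the C1=C10 alkene into conjugation.

**Step 10**
Reactants: 17 methyl (5E,7S,9E)‑3‑acetoxy‑6,10‑dimethyl‑2‑methylidene‑7‑(2‑methylpropanoyloxy)‑12‑oxododeca‑5,9‑dienoate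
Product: 20 methyl (1(10)E,3S,4E,7R,8R)‑8‑acetoxy‑3‑(2‑methylpropanoyloxy)germacra‑1(10),4,11(13)‑trien‑12‑oate, via allyl(ethyl)zinc aldehyde 18 (not isolated), via ethylzinc germacrenyl alkoxide 19 (not isolated)
Conditions: Pd(PPh3)4 (10 mol %), Et2Zn (3 equiv), THF, 2 mM (slow addition of 17), rt; then Ac2O, 0 °C; filtered through neutral alumina, kept below 30 °C
Reagents that add atoms: acetic anhydride, CC(=O)OC(C)=O
Why: Proposed new method: Pd(0) ionises the activated Baylis–Hillman acetate (far faster than the hindered C3 allylic isobutyrate) and Et2Zn transmetalation gives a 2‑(methoxycarbonyl)allylzinc that attacks the C8 aldehyde through C7 in a closed chair (SE2′), closing the ten‑membered ring and regenerating the C11=C13 methylene as in germacrene A formation; the Z‑allylzinc (C6 cis to CH2Zn) puts C6 axial so H‑7/H‑8 come out cis (7R,8R), the facial sense is relayed from C3 by the crown‑like folding of the forming (E,E)‑cyclodeca‑1,5‑diene with the C3 ester and C7 side chain pseudo‑equatorial, and Ac2O traps the zinc alkoxide before it can lactonise; the closest known chemistry is Pd/Et2Zn umpolung allylation of aldehydes by allylic esters (used to close ten‑membered germacrene rings) and the Zn‑mediated 2‑(alkoxycarbonyl)allylation of aldehydes that gives cis‑lactone relationships.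

**Step 11**
Reactants: 20 methyl (1(10)E,3S,4E,7R,8R)‑8‑acetoxy‑3‑(2‑methylpropanoyloxy)germacra‑1(10),4,11(13)‑trien‑12‑oate
Product: 21 methyl (3S,7R,8R,10R)‑8‑acetoxy‑3‑(2‑methylpropanoyloxy)eudesma‑4,11(13)‑dien‑12‑oate
Conditions: CSA (20 mol %), CH2Cl2, 0 °C → rt
Reagents that add atoms: none
Why: acid‑catalysed germacrene → eudesmane transannular cyclisation: protonation at C1 of the more electron‑rich C1=C10 alkene (C4=C5 is deactivated by the allylic ester) gives the C10 cation of the chair–chair conformer with the C3 ester and C7 side chain pseudo‑equatorial, C5 adds across the ring to fix C10 (R, 10β‑methyl), and the C4 cation, stabilised as the cis‑acyloxonium by the neighbouring isobutyrate, loses the anti‑periplanar H‑5α under equilibrating conditions to give the tetrasubstituted Δ4(5) alkene.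

**Step 12**
Reactants: 21 methyl (3S,7R,8R,10R)‑8‑acetoxy‑3‑(2‑methylpropanoyloxy)eudesma‑4,11(13)‑dien‑12‑oate
Product: 22 methyl (3S,5S,7R,8R,10R)‑8‑acetoxy‑5‑hydroperoxy‑3‑(2‑methylpropanoyloxy)eudesma‑4(15),11(13)‑dien‑12‑oate (CNP0244758.1)
Conditions: O2, tetraphenylporphyrin (1 mol %), visible light, CH2Cl2, −20 °C
Reagents that add atoms: oxygen, O=O
Why: Schenck ene reaction: singlet oxygen approaches the tetrasubstituted alkene from the α‑face (anti to the axial C10 methyl and the 8β‑acetate), bonds to C5 and abstracts hydrogen from the C15 methyl (H‑3 geminal to the ester is disfavoured), setting C5 (S, 5α‑OOH) and the exocyclic alkene in one step; the electron‑poor acrylate is inert.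

## Compound list

1 | but‑3‑yn‑1‑ol | C#CCCO | starting material
2 | tert‑butyl(but‑3‑yn‑1‑yloxy)dimethylsilane | C#CCCO[Si](C)(C)C(C)(C)C | intermediate
3 | [(E)‑4‑[(tert‑butyldimethylsilyl)oxy]‑2‑methylbut‑1‑en‑1‑yl]dimethylalane | C[Al](C)/C=C(\C)CCO[Si](C)(C)C(C)(C)C | intermediate (not isolated)
4 | lithium butyl[(E)‑4‑[(tert‑butyldimethylsilyl)oxy]‑2‑methylbut‑1‑en‑1‑yl]dimethylalanate | [Li+].CCCC[Al-](C)(C)/C=C(\C)CCO[Si](C)(C)C(C)(C)C | intermediate (not isolated)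
5 | (E)‑6‑[(tert‑butyldimethylsilyl)oxy]‑4‑methylhex‑3‑en‑1‑ol | OCC/C=C(\C)CCO[Si](C)(C)C(C)(C)C | intermediate
6 | (E)‑6‑[(tert‑butyldimethylsilyl)oxy]‑4‑methylhex‑3‑enal | O=CC/C=C(\C)CCO[Si](C)(C)C(C)(C)C | intermediate
7 | pent‑3‑yn‑1‑ol | CC#CCCO | starting material
8 | triethyl(pent‑3‑yn‑1‑yloxy)silane | CC#CCCO[Si](CC)(CC)CC | intermediate
9 | chloro[(E)‑5‑[(triethylsilyl)oxy]pent‑2‑en‑2‑yl]zirconocene (Cp rings drawn σ‑bonded) | C/C(=C\CCO[Si](CC)(CC)CC)[Zr](Cl)(C1C=CC=C1)C1C=CC=C1 | intermediate (not isolated)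
10 | methyl[(E)‑5‑[(triethylsilyl)oxy]pent‑2‑en‑2‑yl]zinc | C/C(=C\CCO[Si](CC)(CC)CC)[Zn]C | intermediate (not isolated)
11 | methylzinc (3E,5S,7E)‑10‑[(tert‑butyldimethylsilyl)oxy]‑4,8‑dimethyl‑1‑[(triethylsilyl)oxy]deca‑3,7‑dien‑5‑olate | CC[Si](CC)(CC)OCC/C=C(\C)[C@@H](O[Zn]C)C/C=C(\C)CCO[Si](C)(C)C(C)(C)C | intermediate (not isolated)
12 | (3E,5S,7E)‑10‑[(tert‑butyldimethylsilyl)oxy]‑4,8‑dimethyl‑1‑[(triethylsilyl)oxy]deca‑3,7‑dien‑5‑yl 2‑methylpropanoate | CC[Si](CC)(CC)OCC/C=C(\C)[C@@H](OC(=O)C(C)C)C/C=C(\C)CCO[Si](C)(C)C(C)(C)C | intermediate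
13 | (3E,5S,7E)‑10‑[(tert‑butyldimethylsilyl)oxy]‑4,8‑dimethyl‑1‑oxodeca‑3,7‑dien‑5‑yl 2‑methylpropanoate | O=CC/C=C(\C)[C@@H](OC(=O)C(C)C)C/C=C(\C)CCO[Si](C)(C)C(C)(C)C | intermediate
14 | diisobutylaluminium alkoxide of methyl (5E,7S,9E)‑12‑[(tert‑butyldimethylsilyl)oxy]‑3‑hydroxy‑6,10‑dimethyl‑2‑methylidene‑7‑(2‑methylpropanoyloxy)dodeca‑5,9‑dienoate | C=C(C(=O)OC)C(O[Al](CC(C)C)CC(C)C)C/C=C(\C)[C@@H](OC(=O)C(C)C)C/C=C(\C)CCO[Si](C)(C)C(C)(C)C | intermediate (not isolated)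
15 | methyl (5E,7S,9E)‑3‑acetoxy‑12‑[(tert‑butyldimethylsilyl)oxy]‑6,10‑dimethyl‑2‑methylidene‑7‑(2‑methylpropanoyloxy)dodeca‑5,9‑dienoate (C3 epimers) | C=C(C(=O)OC)C(OC(C)=O)C/C=C(\C)[C@@H](OC(=O)C(C)C)C/C=C(\C)CCO[Si](C)(C)C(C)(C)C | intermediate
16 | methyl (5E,7S,9E)‑3‑acetoxy‑12‑hydroxy‑6,10‑dimethyl‑2‑methylidene‑7‑(2‑methylpropanoyloxy)dodeca‑5,9‑dienoate | C=C(C(=O)OC)C(OC(C)=O)C/C=C(\C)[C@@H](OC(=O)C(C)C)C/C=C(\C)CCO | intermediate
17 | methyl (5E,7S,9E)‑3‑acetoxy‑6,10‑dimethyl‑2‑methylidene‑7‑(2‑methylpropanoyloxy)‑12‑oxododeca‑5,9‑dienoate | C=C(C(=O)OC)C(OC(C)=O)C/C=C(\C)[C@@H](OC(=O)C(C)C)C/C=C(\C)CC=O | intermediate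
18 | ethyl[(5E,7S,9E)‑2‑(methoxycarbonyl)‑6,10‑dimethyl‑7‑(2‑methylpropanoyloxy)‑12‑oxododeca‑2,5,9‑trien‑1‑yl]zinc | CC[Zn]CC(C(=O)OC)=CC/C=C(\C)[C@@H](OC(=O)C(C)C)C/C=C(\C)CC=O | intermediate (not isolated)
19 | ethylzinc alkoxide of methyl (1(10)E,3S,4E,7R,8R)‑8‑hydroxy‑3‑(2‑methylpropanoyloxy)germacra‑1(10),4,11(13)‑trien‑12‑oate | C=C(C(=O)OC)[C@H]1C/C=C(\C)[C@@H](OC(=O)C(C)C)C/C=C(\C)C[C@H]1O[Zn]CC | intermediate (not isolated)
20 | methyl (1(10)E,3S,4E,7R,8R)‑8‑acetoxy‑3‑(2‑methylpropanoyloxy)germacra‑1(10),4,11(13)‑trien‑12‑oate (ten‑membered ring; H‑7/H‑8 cis) | C=C(C(=O)OC)[C@H]1C/C=C(\C)[C@@H](OC(=O)C(C)C)C/C=C(\C)C[C@H]1OC(C)=O | intermediate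
21 | methyl (3S,7R,8R,10R)‑8‑acetoxy‑3‑(2‑methylpropanoyloxy)eudesma‑4,11(13)‑dien‑12‑oate (3β‑ester, 8β‑acetate, 10β‑methyl) | C=C(C(=O)OC)[C@H]1CC2=C(C)[C@@H](OC(=O)C(C)C)CC[C@]2(C)C[C@H]1OC(C)=O | intermediate
22 | methyl (3S,5S,7R,8R,10R)‑8‑acetoxy‑5‑hydroperoxy‑3‑(2‑methylpropanoyloxy)eudesma‑4(15),11(13)‑dien‑12‑oate | C=C(C(=O)OC)[C@H]1C[C@@]2(OO)C(=C)[C@@H](OC(=O)C(C)C)CC[C@]2(C)C[C@H]1OC(C)=O | target

## Step count and risks

Total steps: 12. Longest linear sequence: 11 (steps 1–3 and 5–12); step 4 is a one‑step side branch.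

**Step 10 (macrocyclisation).** The risks are the yield of ten‑ring closure, the relay of facial selectivity from the remote C3 centre, Pd ionising the C3 allylic ester, and lactonisation before acetylation. The fallback sets out from 16 and comes back at 20, replacing the in situ Pd/Zn umpolung by an isolable, configurationally stable allylboron pro‑nucleophile and no palladium. Copper(I)‑catalysed SN2′ borylation of the Baylis–Hillman acetate with B2pin2 gives methyl (2E,5E,7S,9E)‑12‑hydroxy‑6,10‑dimethyl‑7‑(2‑methylpropanoyloxy)‑2‑[(pinacolboryl)methyl]dodeca‑2,5,9‑trienoate F1. Dess–Martin oxidation gives the corresponding 12‑oxo allylboronate F2, which is slow to react without activation and can be handled. Heating at high dilution (toluene, 70 °C) or adding catalytic Sc(OTf)3 triggers a Type I macro‑allylboration through a closed chair, stereospecific for the 7,8‑cis relationship because C6 is cis to CH2B. Mild work‑up gives methyl (1(10)E,3S,4E,7R,8R)‑8‑hydroxy‑3‑(2‑methylpropanoyloxy)germacra‑1(10),4,11(13)‑trien‑12‑oate F3, and Ac2O/pyridine returns 20.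

**Step 11 (transannular cyclisation).** The risks are that the kinetic exocyclic alkene does not funnel to Δ4(5), or that prolonged acid ionises the allylic isobutyrate. The fallback sets out from 20 and comes back at 21, separating ring closure from alkene placement and doing the latter by a radical rather than a cationic mechanism. Short exposure to a weak acid (PPTS, CH2Cl2, 0 °C) gives the kinetic product methyl (3S,5R,7R,8R,10R)‑8‑acetoxy‑3‑(2‑methylpropanoyloxy)eudesma‑4(15),11(13)‑dien‑12‑oate F4 (5α‑H). A metal‑hydride hydrogen‑atom‑transfer isomerisation (Co(salen)Cl cat., PhSiH3, benzene, rt) then moves the electron‑rich exocyclic alkene to the tetrasubstituted position to give 21. The tetrasubstituted alkene and the acrylate are poor hydrogen‑atom acceptors, and the C4 radical cannot reach the acrylate in the trans‑fused framework.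

**Step 5 (asymmetric fragment union).** The risks are the regioselectivity of hydrozirconation of the 2‑alkyne and the enantioselectivity with an unbranched, enolisable aldehyde. The fallback sets out from 8 and comes back at 12, setting C3 by reagent‑controlled ketone reduction instead of C–C bond formation. Hydrozirconation–iodination gives (E)‑triethyl[(4‑iodopent‑3‑en‑1‑yl)oxy]silane F5, whose regioisomer is removed by chromatography. Nozaki–Hiyama–Kishi coupling with 6 (CrCl2, NiCl2 cat., DMSO) gives racemic (3E,7E)‑10‑[(tert‑butyldimethylsilyl)oxy]‑4,8‑dimethyl‑1‑[(triethylsilyl)oxy]deca‑3,7‑dien‑5‑ol F6. Dess–Martin oxidation gives the enone (3E,7E)‑10‑[(tert‑butyldimethylsilyl)oxy]‑4,8‑dimethyl‑1‑[(triethylsilyl)oxy]deca‑3,7‑dien‑5‑one F7. CBS reduction ((R)‑Me‑CBS, catecholborane, −78 °C; the α‑methylalkenyl group acts as the large substituent) gives the (3E,5S,7E)‑alcohol F8, and isobutyryl chloride/pyridine returns 12.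

## Further compounds

F1 | step 10 | methyl (2E,5E,7S,9E)‑12‑hydroxy‑6,10‑dimethyl‑7‑(2‑methylpropanoyloxy)‑2‑[(4,4,5,5‑tetramethyl‑1,3,2‑dioxaborolan‑2‑yl)methyl]dodeca‑2,5,9‑trienoate | COC(=O)/C(CB1OC(C)(C)C(C)(C)O1)=C/C/C=C(\C)[C@@H](OC(=O)C(C)C)C/C=C(\C)CCO
F2 | step 10 | methyl (2E,5E,7S,9E)‑6,10‑dimethyl‑7‑(2‑methylpropanoyloxy)‑12‑oxo‑2‑[(4,4,5,5‑tetramethyl‑1,3,2‑dioxaborolan‑2‑yl)methyl]dodeca‑2,5,9‑trienoate | COC(=O)/C(CB1OC(C)(C)C(C)(C)O1)=C/C/C=C(\C)[C@@H](OC(=O)C(C)C)C/C=C(\C)CC=O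
F3 | step 10 | methyl (1(10)E,3S,4E,7R,8R)‑8‑hydroxy‑3‑(2‑methylpropanoyloxy)germacra‑1(10),4,11(13)‑trien‑12‑oate | C=C(C(=O)OC)[C@H]1C/C=C(\C)[C@@H](OC(=O)C(C)C)C/C=C(\C)C[C@H]1O
F4 | step 11 | methyl (3S,5R,7R,8R,10R)‑8‑acetoxy‑3‑(2‑methylpropanoyloxy)eudesma‑4(15),11(13)‑dien‑12‑oate | C=C(C(=O)OC)[C@H]1C[C@H]2C(=C)[C@@H](OC(=O)C(C)C)CC[C@]2(C)C[C@H]1OC(C)=O
F5 | step 5 | (E)‑triethyl[(4‑iodopent‑3‑en‑1‑yl)oxy]silane | I/C(C)=C/CCO[Si](CC)(CC)CC
F6 | step 5 | racemic (3E,7E)‑10‑[(tert‑butyldimethylsilyl)oxy]‑4,8‑dimethyl‑1‑[(triethylsilyl)oxy]deca‑3,7‑dien‑5‑ol | CC[Si](CC)(CC)OCC/C=C(\C)C(O)C/C=C(\C)CCO[Si](C)(C)C(C)(C)C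
F7 | step 5 | (3E,7E)‑10‑[(tert‑butyldimethylsilyl)oxy]‑4,8‑dimethyl‑1‑[(triethylsilyl)oxy]deca‑3,7‑dien‑5‑one | CC[Si](CC)(CC)OCC/C=C(\C)C(=O)C/C=C(\C)CCO[Si](C)(C)C(C)(C)C
F8 | step 5 | (3E,5S,7E)‑10‑[(tert‑butyldimethylsilyl)oxy]‑4,8‑dimethyl‑1‑[(triethylsilyl)oxy]deca‑3,7‑dien‑5‑ol | CC[Si](CC)(CC)OCC/C=C(\C)[C@@H](O)C/C=C(\C)CCO[Si](C)(C)C(C)(C)C
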